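**Assumption:** the SMILES has no stereocentre and no stereogenic double bond, so the target is achiral and needs no enantiocontrol. The transient stereocentres in 7, 10 and 17–19 form as mixtures and are all erased later.

## Retrosynthetic overview
1. The 3-CHO comes from a 3-CO2Me group (reduce, then oxidise), and both OH groups are unmasked last from TBDPS ethers.
2. The furan is the only ring built. It closes late (O1–C2) by acid cyclodehydration of an α-(2-hydroxyaryl)-β-keto ester.
3. The β-keto ester comes from oxidation of a β-hydroxy ester, itself made by an intermolecular aldol (C2–C3 bond) between the enolate of arylacetate 13 and O-silyl vanillin 15.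
4. Arylacetate 13 comes from oxidative cleavage of an ortho-allyl group installed by O-allylation and aromatic Claisen rearrangement.
5. The hydroxypropyl chain comes from hydroboration of eugenol. Both benzene rings are bought (eugenol, vanillin).

## Route

Step 1
Reactants: 1 eugenol (4-allyl-2-methoxyphenol)
Product: 3 dihydroconiferyl alcohol (4-(3-hydroxypropyl)-2-methoxyphenol), via bis(9-BBN) adduct 2 (not isolated)
Conditions: 9-BBN (2.5 equiv), THF, 0 °C → rt; then 3 M NaOH, 30% H2O2, 0 °C → rt; acidify to pH 5
Reagents that add atoms: hydrogen peroxide, OO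
Why: In this Brown hydroboration–oxidation, bulky 9-BBN adds anti-Markovnikov to the terminal alkene (the phenol only consumes one extra equivalent as a hydrolysable aryl borinate) and alkaline H2O2 converts C–B into the primary alcohol without creating a stereocentre.

Step 2
Reactants: 3 dihydroconiferyl alcohol; 4 allyl bromide
Product: 5 3-[4-(allyloxy)-3-methoxyphenyl]propan-1-ol
Conditions: allyl bromide (1.2 equiv), K2CO3, acetone, reflux
Reagents that add atoms: allyl bromide (4), C=CCBr
Why: In this Williamson ether synthesis K2CO3 deprotonates only the phenol (pKa about 10), so the aliphatic alcohol stays untouched.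

Step 3
Reactants: 5 3-[4-(allyloxy)-3-methoxyphenyl]propan-1-ol
Product: 6 [3-(4-allyloxy-3-methoxyphenyl)propoxy](tert-butyl)diphenylsilane
Conditions: TBDPSCl, imidazole, DMF, 0 °C → rt
Reagents that add atoms: tert-butyl(chloro)diphenylsilane, CC(C)(C)[Si](Cl)(c1ccccc1)c1ccccc1
Why: Imidazole-promoted silylation of the only free OH installs a group that tolerates 200 °C, oxidants, enolates, TFA and DIBAL-H.

Step 4
Reactants: 6 allyl aryl ether
Product: 8 2-allyl-4-[3-(tert-butyldiphenylsilyloxy)propyl]-6-methoxyphenol, via 6-allyl-dienone 7 (not isolated)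
Conditions: PhNEt2, 200 °C, Ar
Reagents that add atoms: none
Why: The aromatic Claisen [3,3]-rearrangement can end productively only at the single H-bearing ortho carbon (the other ortho position carries OMe, the para position carries the chain), and the racemic sp3 centre of dienone 7 disappears on tautomerisation to the phenol.

Step 5
Reactants: 8 ortho-allyl phenol
Product: 9 1-allyl-5-[3-(tert-butyldiphenylsilyloxy)propyl]-3-methoxy-2-(methoxymethoxy)benzene
Conditions: MOMCl, i-Pr2NEt, CH2Cl2, 0 °C → rt
Reagents that add atoms: chloromethyl methyl ether, COCCl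
Why: O-alkylation to the MOM acetal masks the phenol (no lactol formation in step 6, no acidic proton in step 10) and later serves as the acid-labile trigger for ring closure.

Step 6
Reactants: 9 MOM-protected allylarene
Product: 11 2-{5-[3-(tert-butyldiphenylsilyloxy)propyl]-3-methoxy-2-(methoxymethoxy)phenyl}acetaldehyde, via vicinal diol 10 (not isolated)
Conditions: OsO4 (2 mol %), NaIO4 (4 equiv), 2,6-lutidine, dioxane/H2O 3:1, rt
Reagents that add atoms: osmium tetroxide, O=[Os](=O)(=O)=O (delivers the O, recycled by sodium periodate, [Na+].[O-]I(=O)(=O)=O)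
Why: In the Lemieux–Johnson oxidation the only alkene is dihydroxylated (racemic diol, centre destroyed at once) and cleaved by periodate, while lutidine suppresses side reactions of the arylacetaldehyde.

Step 7
Reactants: 11 arylacetaldehyde (used crude)
Product: 12 2-{5-[3-(tert-butyldiphenylsilyloxy)propyl]-3-methoxy-2-(methoxymethoxy)phenyl}acetic acid
Conditions: NaClO2, NaH2PO4, 2-methyl-2-butene, t-BuOH/H2O, 0 °C → rt
Reagents that add atoms: sodium chlorite, [Na+].[O-]Cl=O
Why: The Pinnick oxidation converts the aldehyde at pH about 4 without touching the MOM or TBDPS groups, and the alkene scavenger removes HOCl before it can chlorinate the electron-rich ring.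

Step 8
Reactants: 12 arylacetic acid
Product: 13 methyl 2-{5-[3-(tert-butyldiphenylsilyloxy)propyl]-3-methoxy-2-(methoxymethoxy)phenyl}acetate
Conditions: MeI, K2CO3, DMF, rt
Reagents that add atoms: iodomethane, CI
Why: SN2 O-alkylation of the carboxylate is an acid-free esterification that spares the MOM acetal, and no other nucleophilic site is present.

Step 9
Reactants: 14 vanillin
Product: 15 4-(tert-butyldiphenylsilyloxy)-3-methoxybenzaldehyde
Conditions: TBDPSCl, imidazole, DMF, rt
Reagents that add atoms: tert-butyl(chloro)diphenylsilane, CC(C)(C)[Si](Cl)(c1ccccc1)c1ccccc1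
Why: Silylation removes the acidic phenol proton that would quench the enolate, and using the same silyl group as on the side chain allows a single final deprotection.

Step 10
Reactants: 13 methyl arylacetate; 15 O-TBDPS-vanillin
Product: 17 methyl 3-[4-(tert-butyldiphenylsilyloxy)-3-methoxyphenyl]-2-{5-[3-(tert-butyldiphenylsilyloxy)propyl]-3-methoxy-2-(methoxymethoxy)phenyl}-3-hydroxypropanoate (racemic syn/anti mixture), via lithium enolate 16 (not isolated)
Conditions: LDA (1.1 equiv), THF, −78 °C; then 15, −78 °C; AcOH quench at −78 °C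
Reagents that add atoms: none
Why: In this intermolecular aldol addition the quantitatively preformed arylacetate enolate meets a non-enolisable aldehyde, the cold acidic quench blocks retro-aldol, and the two new stereocentres are left uncontrolled because both become sp2 carbons C3 and C2 of the furan.

Step 11
Reactants: 17 aldol adduct
Product: 18 methyl 3-[4-(tert-butyldiphenylsilyloxy)-3-methoxyphenyl]-2-{5-[3-(tert-butyldiphenylsilyloxy)propyl]-3-methoxy-2-(methoxymethoxy)phenyl}-3-oxopropanoate
Conditions: DMP (1.3 equiv), CH2Cl2, 0 °C → rt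
Reagents that add atoms: none
Why: The Dess–Martin oxidation converts the benzylic secondary alcohol to the aryl ketone under near-neutral, base-free conditions, so neither retro-aldol nor E1cB dehydration competes, and both diastereomers converge on one keto ester.

Step 12
Reactants: 18 β-keto ester
Product: 20 methyl 2-[4-(tert-butyldiphenylsilyloxy)-3-methoxyphenyl]-5-[3-(tert-butyldiphenylsilyloxy)propyl]-7-methoxy-1-benzofuran-3-carboxylate, via free phenol keto ester 19 (not isolated)
Conditions: TFA/CH2Cl2 1:4, 0 °C → rt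
Reagents that add atoms: none
Why: TFA cleaves the aryl MOM acetal under conditions that TBDPS ethers survive (as in Boc removals), and the freed phenol adds to the adjacent aryl ketone and loses water in an acid-catalysed cyclodehydration driven by benzofuran aromaticity, which erases the last stereocentre.

Step 13
Reactants: 20 benzofuran-3-carboxylate
Product: 21 {2-[4-(tert-butyldiphenylsilyloxy)-3-methoxyphenyl]-5-[3-(tert-butyldiphenylsilyloxy)propyl]-7-methoxy-1-benzofuran-3-yl}methanol
Conditions: DIBAL-H (3 equiv), CH2Cl2, −78 → 0 °C; aq Rochelle salt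
Reagents that add atoms: none
Why: Excess DIBAL-H reduces the only carbonyl group completely to the primary alcohol, leaves both silyl ethers intact, and the neutral tartrate work-up protects the acid-sensitive heterobenzylic carbinol.

Step 14
Reactants: 21 3-(hydroxymethyl)benzofuran
Product: 22 2-[4-(tert-butyldiphenylsilyloxy)-3-methoxyphenyl]-5-[3-(tert-butyldiphenylsilyloxy)propyl]-7-methoxy-1-benzofuran-3-carbaldehyde
Conditions: activated MnO2 (15 equiv), CH2Cl2, rt
Reagents that add atoms: none
Why: MnO2 oxidation of the activated heterobenzylic alcohol stops cleanly at the aldehyde, and the phenol and aliphatic OH are still masked.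

Step 15
Reactants: 22 bis-TBDPS aldehyde
Product: 23 2-(4-hydroxy-3-methoxyphenyl)-5-(3-hydroxypropyl)-7-methoxy-1-benzofuran-3-carbaldehyde (target)
Conditions: TBAF (3 equiv), AcOH (3 equiv), THF, 0 °C → rt
Reagents that add atoms: none
Why: Fluoride-driven desilylation (strong Si–F bond) removes the aryl and alkyl TBDPS groups together, and the acetic acid buffer keeps the medium mild for the non-enolisable aldehyde and the liberated phenol.

## Compound list
1 | eugenol | C=CCc1ccc(O)c(OC)c1 | starting material
2 | 9-[3-(4-{(9-borabicyclo[3.3.1]nonan-9-yl)oxy}-3-methoxyphenyl)propyl]-9-borabicyclo[3.3.1]nonane | COc1cc(CCCB2C3CCCC2CCC3)ccc1OB1C2CCCC1CCC2 | intermediate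
3 | dihydroconiferyl alcohol | COc1cc(CCCO)ccc1O | intermediate
4 | allyl bromide | C=CCBr | starting material
5 | 3-[4-(allyloxy)-3-methoxyphenyl]propan-1-ol | C=CCOc1ccc(CCCO)cc1OC | intermediate
6 | [3-(4-allyloxy-3-methoxyphenyl)propoxy](tert-butyl)diphenylsilane | C=CCOc1ccc(CCCO[Si](c2ccccc2)(c2ccccc2)C(C)(C)C)cc1OC | intermediate
7 | 6-allyl-4-[3-(TBDPS-oxy)propyl]-2-methoxycyclohexa-2,4-dien-1-one (racemic) | C=CCC1C=C(CCCO[Si](c2ccccc2)(c2ccccc2)C(C)(C)C)C=C(OC)C1=O | intermediate
8 | 2-allyl-4-[3-(TBDPS-oxy)propyl]-6-methoxyphenol | C=CCc1cc(CCCO[Si](c2ccccc2)(c2ccccc2)C(C)(C)C)cc(OC)c1O | intermediate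
9 | 1-allyl-5-[3-(TBDPS-oxy)propyl]-3-methoxy-2-(methoxymethoxy)benzene | C=CCc1cc(CCCO[Si](c2ccccc2)(c2ccccc2)C(C)(C)C)cc(OC)c1OCOC | intermediate
10 | 3-aryl-propane-1,2-diol from 9 (racemic) | OCC(O)Cc1cc(CCCO[Si](c2ccccc2)(c2ccccc2)C(C)(C)C)cc(OC)c1OCOC | intermediate
11 | arylacetaldehyde | O=CCc1cc(CCCO[Si](c2ccccc2)(c2ccccc2)C(C)(C)C)cc(OC)c1OCOC | intermediate
12 | arylacetic acid | OC(=O)Cc1cc(CCCO[Si](c2ccccc2)(c2ccccc2)C(C)(C)C)cc(OC)c1OCOC | intermediate
13 | methyl arylacetate | COC(=O)Cc1cc(CCCO[Si](c2ccccc2)(c2ccccc2)C(C)(C)C)cc(OC)c1OCOC | intermediate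
14 | vanillin | COc1cc(C=O)ccc1O | starting material
15 | 4-(tert-butyldiphenylsilyloxy)-3-methoxybenzaldehyde | COc1cc(C=O)ccc1O[Si](c1ccccc1)(c1ccccc1)C(C)(C)C | intermediate
16 | lithium enolate of 13 | [Li+].COC([O-])=Cc1cc(CCCO[Si](c2ccccc2)(c2ccccc2)C(C)(C)C)cc(OC)c1OCOC | intermediate
17 | aldol adduct (β-hydroxy ester, racemic syn/anti mixture) | COC(=O)C(C(O)c1ccc(O[Si](c2ccccc2)(c2ccccc2)C(C)(C)C)c(OC)c1)c1cc(CCCO[Si](c2ccccc2)(c2ccccc2)C(C)(C)C)cc(OC)c1OCOC | intermediate
18 | β-keto ester (racemic, keto/enol) | COC(=O)C(C(=O)c1ccc(O[Si](c2ccccc2)(c2ccccc2)C(C)(C)C)c(OC)c1)c1cc(CCCO[Si](c2ccccc2)(c2ccccc2)C(C)(C)C)cc(OC)c1OCOC | intermediate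
19 | free phenol β-keto ester | COC(=O)C(C(=O)c1ccc(O[Si](c2ccccc2)(c2ccccc2)C(C)(C)C)c(OC)c1)c1cc(CCCO[Si](c2ccccc2)(c2ccccc2)C(C)(C)C)cc(OC)c1O | intermediate
20 | bis-TBDPS methyl 2-arylbenzofuran-3-carboxylate | COC(=O)c1c(-c2ccc(O[Si](c3ccccc3)(c3ccccc3)C(C)(C)C)c(OC)c2)oc2c(OC)cc(CCCO[Si](c3ccccc3)(c3ccccc3)C(C)(C)C)cc12 | intermediate
21 | bis-TBDPS 3-(hydroxymethyl)benzofuran | OCc1c(-c2ccc(O[Si](c3ccccc3)(c3ccccc3)C(C)(C)C)c(OC)c2)oc2c(OC)cc(CCCO[Si](c3ccccc3)(c3ccccc3)C(C)(C)C)cc12 | intermediate
22 | bis-TBDPS benzofuran-3-carbaldehyde | O=Cc1c(-c2ccc(O[Si](c3ccccc3)(c3ccccc3)C(C)(C)C)c(OC)c2)oc2c(OC)cc(CCCO[Si](c3ccccc3)(c3ccccc3)C(C)(C)C)cc12 | intermediate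
23 | 2-(4-hydroxy-3-methoxyphenyl)-5-(3-hydroxypropyl)-7-methoxy-1-benzofuran-3-carbaldehyde | COc1cc(-c2oc3c(OC)cc(CCCO)cc3c2C=O)ccc1O | target

## Step count and risks
Total steps: 15. Longest linear sequence: 14 (steps 1–8 and 10–15, from eugenol). Step 9 is the one-step side branch from vanillin.

**Step 10 (aldol).** A stabilised arylacetate enolate and an electron-rich benzaldehyde give an aldolate that can revert, so conversion may be poor.
- The fallback sets out from 15 and 13.
- Pinnick oxidation of 15 gives 4-(tert-butyldiphenylsilyloxy)-3-methoxybenzoic acid F1.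
- CDI in THF converts F1 into 1-[4-(tert-butyldiphenylsilyloxy)-3-methoxybenzoyl]imidazole F2.
- Enolate 16, now made from 13 with 2.2 equiv LiHMDS in THF at −78 °C, is C-acylated by F2 in a crossed Claisen condensation. Deprotonation of the product makes this irreversible.
- The fallback comes back at 18, so 17 and the oxidation step drop out.

**Step 12 (MOM cleavage and cyclodehydration).** The side-chain silyl ether may erode in acid, or the released formaldehyde may attack the electron-rich rings.
- The fallback sets out from 18 and removes the silyl groups on purpose.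
- TBAF/AcOH in THF gives methyl 3-(4-hydroxy-3-methoxyphenyl)-2-[5-(3-hydroxypropyl)-3-methoxy-2-(methoxymethoxy)phenyl]-3-oxopropanoate F3.
- HCl in MeOH at 60 °C is forcing. It traps formaldehyde as its dimethyl acetal and reopens any lactone. It closes the ring to methyl 2-(4-hydroxy-3-methoxyphenyl)-5-(3-hydroxypropyl)-7-methoxy-1-benzofuran-3-carboxylate F4.
- Because both hydroxyls carry the same group in the main line, unselective bis-silylation of F4 (TBDPSCl 2.5 equiv, imidazole, DMF) comes back at 20.

**Step 6 (oxidative cleavage).** The arylacetaldehyde 11 is enolisable and prone to self-condensation and air oxidation.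
- The fallback sets out from 9 and never accumulates the aldehyde.
- Ozonolysis in CH2Cl2 with 2.5 M NaOH in MeOH at −78 °C (Sudan Red end-point indicator to spare the arene) oxidises the intermediate hemiacetal and methoxy hydroperoxide directly to the methyl ester.
- It comes back at 13 and skips 11 and 12. It makes no new compound (F0).

## Further compounds
F1 | step 10 | 4-(tert-butyldiphenylsilyloxy)-3-methoxybenzoic acid | COc1cc(C(=O)O)ccc1O[Si](c1ccccc1)(c1ccccc1)C(C)(C)C
F2 | step 10 | 1-[4-(tert-butyldiphenylsilyloxy)-3-methoxybenzoyl]imidazole | COc1cc(C(=O)n2ccnc2)ccc1O[Si](c1ccccc1)(c1ccccc1)C(C)(C)C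
F3 | step 12 | methyl 3-(4-hydroxy-3-methoxyphenyl)-2-[5-(3-hydroxypropyl)-3-methoxy-2-(methoxymethoxy)phenyl]-3-oxopropanoate | COC(=O)C(C(=O)c1ccc(O)c(OC)c1)c1cc(CCCO)cc(OC)c1OCOC
F4 | step 12 | methyl 2-(4-hydroxy-3-methoxyphenyl)-5-(3-hydroxypropyl)-7-methoxy-1-benzofuran-3-carboxylate | COC(=O)c1c(-c2ccc(O)c(OC)c2)oc2c(OC)cc(CCCO)cc12
F0 | step 6 | none | none
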